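**Retrosynthetic overview**
- Target ⇒ C6–O disconnection: the octatrienoate is installed last, by outside attack of the carboxylate on an α-face allylpalladium generated from the silyl dienol ether of 9α-hydroxy-12-oxodrim-7-en-11-oic acid (sets 6β).
- That enal acid ⇒ C12–O disconnection: singlet-oxygen ene reaction and dehydration of 9α-hydroxydrim-8(12)-en-11-oic acid.
- That acid ⇒ C9–O disconnection: α-face hydroxylation of the dienediolate of drim-8-en-11-oic acid (sets 9α-OH).
- Drim-8-en-11-oic acid ⇒ drim-8-en-11-al ⇒ (+)-sclareolide by excision of one carbon (ketene acetal ozonolysis, loss of the C8 carbonate).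
- Rings: none is built. Rings A and B with C5 and C10 come intact from sclareolide; only its lactone ring is opened (step 1).

Assumption: (2E,4E,6E)-octa-2,4,6-trienoic acid is bought; drimane numbering is used (C11 on C9, C12 on C8), every compound keeps the 5α-H/10β-CH3 trans-decalin of (+)-sclareolide, and aldehyde–acids are written in their open form.

**Step 1**
Reactants: 1 (+)-sclareolide
Product: 5 drim-8-en-11-al, via lithium enolate 2 (not isolated), via silyl ketene acetal 3 (not isolated), via carbonate aldehyde 4 (not isolated)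
Conditions: LiN(iPr)2, THF, −78 °C; TBSCl, DMPU, −78 → 0 °C; solvent change to CH2Cl2; O3, pyridine, −78 °C; then DBU, −78 °C → rt
Reagents that add atoms: ozone, [O-][O+]=O
Why: O-silylation of the lactone enolate gives an electron-rich ketene acetal whose C11=C12 bond is cleaved by pyridine-promoted reductive ozonolysis to the C11 aldehyde carrying an 8α-silyl carbonate, and DBU then expels that carbonate (E1cB, as CO2 and silanol) to give the conjugated enal, so C12 is excised in one flask without touching C5 or C10.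

**Step 2**
Reactants: 5 drim-8-en-11-al
Product: 6 drim-8-en-11-oic acid
Conditions: NaClO2, NaH2PO4, 2-methyl-2-butene, tBuOH/H2O, rt
Reagents that add atoms: sodium chlorite, [Na+].[O-]Cl=O
Why: Pinnick oxidation converts the hindered enal into the acid while 2-methyl-2-butene scavenges HOCl and so protects the tetrasubstituted alkene.

**Step 3**
Reactants: 6 drim-8-en-11-oic acid
Product: 8 9α-hydroxydrim-8(12)-en-11-oic acid, via dilithium dienediolate 7 (not isolated)
Conditions: LiN(iPr)2 (2.5 equiv), THF, −78 → 0 °C; then 2-(phenylsulfonyl)-3-phenyloxaziridine, −78 °C; aq. HCl work-up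
Reagents that add atoms: 2-(phenylsulfonyl)-3-phenyloxaziridine, O=S(=O)(c1ccccc1)N1OC1c1ccccc1
Why: After carboxylate formation the base removes a hydrogen of the C12 methyl group, which lies syn to the carboxylate (kinetic γ-deprotonation), and the dienediolate is hydroxylated at its α-carbon C9 by the sulfonyloxaziridine (Davis oxidation) from the α face opposite the axial 10β-methyl, which sets 9α-OH/9β-CO2H and leaves the 8(12)-exocyclic alkene.

**Step 4**
Reactants: 8 9α-hydroxydrim-8(12)-en-11-oic acid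
Product: 11 9α-hydroxy-12-oxodrim-7-en-11-oic acid, via allylic hydroperoxide 9 (not isolated), via pseudo-acetate 10 (not isolated)
Conditions: O2, tetraphenylporphyrin (cat.), white LED, CH2Cl2, 0 °C; then Ac2O, pyridine, DMAP (cat.), 0 °C → rt; then H2O/THF, rt
Reagents that add atoms: dioxygen (as singlet oxygen), O=O
Why: In the Schenck ene reaction the exocyclic alkene can only give up an allylic hydrogen from C7, so oxygen is delivered to C12 and the double bond moves to C7=C8; Ac2O/pyridine dehydrates the primary hydroperoxide to the aldehyde (Kornblum–DeLaMare-type elimination), and the pseudo-acetate in which the aldehyde–acid is captured is hydrolysed by water.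

**Step 5**
Reactants: 11 9α-hydroxy-12-oxodrim-7-en-11-oic acid
Product: 12 triethylsilyl 9α,12-bis(triethylsilyloxy)drima-6,8(12)-dien-11-oate
Conditions: Et3SiOTf (4 equiv), Et3N (6 equiv), CH2Cl2, −78 → 0 °C; non-aqueous work-up
Reagents that add atoms: triethylsilyl trifluoromethanesulfonate, CC[Si](CC)(CC)OS(=O)(=O)C(F)(F)F
Why: Soft enolisation (silyl dienol ether formation): the silyl triflate activates the enal oxygen and Et3N removes a C6 hydrogen, the only γ-hydrogens available because C9 is quaternary, while the acid and the tertiary alcohol are silylated in the same operation.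

**Step 6**
Reactants: 12 triethylsilyl 9α,12-bis(triethylsilyloxy)drima-6,8(12)-dien-11-oate; 13 (2E,4E,6E)-octa-2,4,6-trienoic acid
Product: 15 ustusoic acid B [6β-((2E,4E,6E)-octa-2,4,6-trienoyloxy)-9α-hydroxy-12-oxodrim-7-en-11-oic acid], via bis-silyl acyloxy enal 14 (not isolated)
Conditions: PdCl2(MeCN)2 (10 mol %), LiCl (20 mol %), 1,4-benzoquinone (1.2 equiv), 2,6-lutidine (20 mol %), 13 (1.5 equiv), acetone, 0 °C → rt; then HF·pyridine, THF, 0 °C
Reagents that add atoms: none
Why: Proposed new method: oxidative γ-acyloxylation of a silyl dienol ether, in which divalent palladium attacks the electron-rich diene at C6 from the open α face with loss of the silyl group (as in the Saegusa–Ito oxidation) to give an η3-allylpalladium spanning C6–C7–C8 on the α face; chloride ligands keep the carboxylate off the metal, so the trienoate attacks the C6 terminus from outside, anti to palladium and therefore from the β face (Tsuji–Trost-type outer-sphere attack, directed to C6 because this restores the C7=C8–CHO conjugation and C8 is fully substituted), which forms the C6–O bond and sets the 6β configuration; benzoquinone reoxidises zerovalent palladium and HF·pyridine removes the silyl groups; the closest known reactions are the Saegusa–Ito oxidation and the chloride-controlled PdCl2/benzoquinone cis-1,4-diacyloxylation of 1,3-dienes.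

**Compound list**
1 | (+)-sclareolide, (3aR,5aS,9aS,9bR)-3a,6,6,9a-tetramethyldecahydronaphtho[2,1-b]furan-2(1H)-one | C1C[C@@]3(C)OC(=O)C[C@@H]3[C@@]2(C)CCCC(C)(C)[C@H]12 | starting material
2 | lithium enolate of sclareolide (C11=C12 enolate) | C1C[C@@]3(C)OC([O-])=C[C@@H]3[C@@]2(C)CCCC(C)(C)[C@H]12.[Li+] | intermediate
3 | tert-butyldimethylsilyl ketene acetal of sclareolide (C11=C12, 12-OTBS, 8α-O retained) | C1C[C@@]3(C)OC(O[Si](C)(C)C(C)(C)C)=C[C@@H]3[C@@]2(C)CCCC(C)(C)[C@H]12 | intermediate
4 | 8α-[(tert-butyldimethylsilyloxy)carbonyloxy]driman-11-al (9α-H, 9β-CHO) | C1C[C@@](C)(OC(=O)O[Si](C)(C)C(C)(C)C)[C@H](C=O)[C@@]2(C)CCCC(C)(C)[C@H]12 | intermediate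
5 | drim-8-en-11-al | C1CC(C)=C(C=O)[C@@]2(C)CCCC(C)(C)[C@H]12 | intermediate
6 | drim-8-en-11-oic acid | C1CC(C)=C(C(=O)O)[C@@]2(C)CCCC(C)(C)[C@H]12 | intermediate
7 | dilithium dienediolate of 6 (C9=C11 and C8=C12 double bonds) | C1CC(=C)C(=C([O-])[O-])[C@@]2(C)CCCC(C)(C)[C@H]12.[Li+].[Li+] | intermediate
8 | 9α-hydroxydrim-8(12)-en-11-oic acid | C1CC(=C)[C@](O)(C(=O)O)[C@@]2(C)CCCC(C)(C)[C@H]12 | intermediate
9 | 12-hydroperoxy-9α-hydroxydrim-7-en-11-oic acid | C1C=C(COO)[C@](O)(C(=O)O)[C@@]2(C)CCCC(C)(C)[C@H]12 | intermediate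
10 | 12-acetoxy-9α-hydroxydrim-7-en-11,12-olide (pseudo-acetate, both C12 epimers) | C1C=C3C(OC(C)=O)OC(=O)[C@]3(O)[C@@]2(C)CCCC(C)(C)[C@H]12 | intermediate
11 | 9α-hydroxy-12-oxodrim-7-en-11-oic acid | C1C=C(C=O)[C@](O)(C(=O)O)[C@@]2(C)CCCC(C)(C)[C@H]12 | intermediate
12 | triethylsilyl 9α,12-bis(triethylsilyloxy)drima-6,8(12)-dien-11-oate (C8=C12 geometry not fixed) | C1=CC(=CO[Si](CC)(CC)CC)[C@](O[Si](CC)(CC)CC)(C(=O)O[Si](CC)(CC)CC)[C@@]2(C)CCCC(C)(C)[C@H]12 | intermediate
13 | (2E,4E,6E)-octa-2,4,6-trienoic acid | C/C=C/C=C/C=C/C(=O)O | starting material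
14 | triethylsilyl 6β-[(2E,4E,6E)-octa-2,4,6-trienoyloxy]-12-oxo-9α-(triethylsilyloxy)drim-7-en-11-oate | C/C=C/C=C/C=C/C(=O)O[C@@H]1C=C(C=O)[C@](O[Si](CC)(CC)CC)(C(=O)O[Si](CC)(CC)CC)[C@@]2(C)CCCC(C)(C)[C@H]12 | intermediate
15 | ustusoic acid B, 6β-[(2E,4E,6E)-octa-2,4,6-trienoyloxy]-9α-hydroxy-12-oxodrim-7-en-11-oic acid | C/C=C/C=C/C=C/C(=O)O[C@@H]1C=C(C=O)[C@](O)(C(=O)O)[C@@]2(C)CCCC(C)(C)[C@H]12 | target

**Step count and risks**
Total step count: 6. Longest linear sequence: 6 steps (1 → 15).

Steps most likely to fail: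

Step 3. The base may take a C7 hydrogen instead of a C12 hydrogen, or the oxidant may attack the γ-carbon C12 instead of C9. The fallback makes the 9α-hydroxyl by epoxide isomerisation instead of enolate oxygenation and sets out from 5. Luche reduction (NaBH4, CeCl3·7H2O, MeOH) gives drim-8-en-11-ol F1. mCPBA epoxidises the tetrasubstituted alkene from the α face to 8α,9α-epoxydriman-11-ol F2. Al(OiPr)3 in refluxing toluene isomerises the epoxide to the exocyclic allylic alcohol drim-8(12)-ene-9α,11-diol F3. TEMPO/PhI(OAc)2 oxidises the primary alcohol to 9α-hydroxydrim-8(12)-en-11-al F4, and Pinnick oxidation comes back to the route at 8.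

Step 4. The 1,1-disubstituted alkene of 8 is a slow ene partner for singlet oxygen and is further deactivated by the neighbouring hydroxyl and carboxyl groups. The fallback uses a Riley oxidation instead of the Schenck ene reaction and sets out from 8. RhCl3·3H2O (cat.) in hot ethanol moves the double bond into ring B to give 9α-hydroxydrim-7-en-11-oic acid F5. SeO2 in refluxing dioxane then oxidises its C12 methyl group to the aldehyde, coming back at 11.

Step 6 (the new step). The β face at C6 is flanked by the 4β- and 10β-methyl groups, so outside attack may lose to β-hydride elimination toward C5 (giving a 5,7-dienal) or to inner-sphere delivery (giving the 6α ester). The fallback uses known chemistry and sets C6 by hydride delivery to a ketone; it sets out from 11. MeOH with catalytic TsOH gives the methyl pseudo-ester 9α-hydroxy-12-methoxydrim-7-en-11,12-olide F6, which masks both the aldehyde and the acid. CrO3·3,5-dimethylpyrazole oxidises the allylic C6 methylene to 9α-hydroxy-12-methoxy-6-oxodrim-7-en-11,12-olide F7. Luche reduction, with hydride entering from the α face, gives 6β,9α-dihydroxy-12-methoxydrim-7-en-11,12-olide F8. (2E,4E,6E)-Octa-2,4,6-trienoyl chloride F9, made from 13 with (COCl)2 and catalytic DMF, acylates the 6β-hydroxyl (pyridine, DMAP) to 6β-[(2E,4E,6E)-octa-2,4,6-trienoyloxy]-9α-hydroxy-12-methoxydrim-7-en-11,12-olide F10. 1 M HCl in THF hydrolyses the pseudo-ester and comes back at 15.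

**Further compounds**
F1 | step 3 | drim-8-en-11-ol | C1CC(C)=C(CO)[C@@]2(C)CCCC(C)(C)[C@H]12
F2 | step 3 | 8α,9α-epoxydriman-11-ol | C1C[C@@]3(C)O[C@@]3(CO)[C@@]2(C)CCCC(C)(C)[C@H]12
F3 | step 3 | drim-8(12)-ene-9α,11-diol | C1CC(=C)[C@](O)(CO)[C@@]2(C)CCCC(C)(C)[C@H]12
F4 | step 3 | 9α-hydroxydrim-8(12)-en-11-al | C1CC(=C)[C@](O)(C=O)[C@@]2(C)CCCC(C)(C)[C@H]12
F5 | step 4 | 9α-hydroxydrim-7-en-11-oic acid | C1C=C(C)[C@](O)(C(=O)O)[C@@]2(C)CCCC(C)(C)[C@H]12
F6 | step 6 | 9α-hydroxy-12-methoxydrim-7-en-11,12-olide (both C12 epimers) | C1C=C3C(OC)OC(=O)[C@]3(O)[C@@]2(C)CCCC(C)(C)[C@H]12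
F7 | step 6 | 9α-hydroxy-12-methoxy-6-oxodrim-7-en-11,12-olide | O=C1C=C3C(OC)OC(=O)[C@]3(O)[C@@]2(C)CCCC(C)(C)[C@H]12
F8 | step 6 | 6β,9α-dihydroxy-12-methoxydrim-7-en-11,12-olide | O[C@@H]1C=C3C(OC)OC(=O)[C@]3(O)[C@@]2(C)CCCC(C)(C)[C@H]12
F9 | step 6 | (2E,4E,6E)-octa-2,4,6-trienoyl chloride | C/C=C/C=C/C=C/C(=O)Cl
F10 | step 6 | 6β-[(2E,4E,6E)-octa-2,4,6-trienoyloxy]-9α-hydroxy-12-methoxydrim-7-en-11,12-olide | C/C=C/C=C/C=C/C(=O)O[C@@H]1C=C3C(OC)OC(=O)[C@]3(O)[C@@]2(C)CCCC(C)(C)[C@H]12
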